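The benzo ring of the indole is taken apart into three alkynes. The adjacent bromines on C5 and C6 sit on two carbons that can come from one alkyne, so that alkyne is bis(trimethylsilyl)acetylene and the silyl groups mark both positions for later ipso-bromination. A cobalt-catalysed [2+2+2] cocyclisation of this alkyne with a sulfonamide-linked diyne forms C3a–C7a, C4–C5 and C6–C7 in one operation and closes the five-membered nitrogen ring (N1, C2, C3, C3a, C7a) together with the benzene ring. The precursor is an N-tosyl ynamide carrying a terminal N-ethynyl group and a but-3-ynyl chain on the same nitrogen. Bromine, N-methyl and the aminomethyl group follow.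

Key step: step 5

Remark on the chemistry: the target has no stereocentre and no other stereogenic element, so the question of a single enantiomer does not arise; the route leads to the one achiral compound.

**Route**

Step 1
Reactants: 1 but-3-yn-1-amine; 2 4-toluenesulfonyl chloride
Product: 3 N-(but-3-yn-1-yl)-4-methylbenzenesulfonamide
Conditions: Et3N (1.5 equiv), CH2Cl2, 0 °C → rt
Reagents that add atoms: none
Why: N-sulfonylation of a primary amine with a sulfonyl chloride is fast and selective for nitrogen, and the terminal alkyne is inert to these conditions.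

Step 2
Reactants: 4 bis(trimethylsilyl)acetylene; 5 (diacetoxyiodo)benzene
Product: 7 phenyl[(trimethylsilyl)ethynyl]iodonium trifluoromethanesulfonate, via mixed acetate triflate iodane 6 (not isolated)
Conditions: Tf2O (0.5 equiv), CH2Cl2, 0 °C, 30 min; then 4 (1.0 equiv), 0 °C → rt; precipitation with Et2O/hexane
Reagents that add atoms: trifluoromethanesulfonic anhydride, O=S(=O)(OS(=O)(=O)C(F)(F)F)C(F)(F)F
Why: Ligand exchange makes the iodine(III) centre strongly electrophilic, and it replaces one silyl group of the alkyne by ipso attack (silicon–iodine(III) exchange), the standard preparation of alkynyl(aryl)iodonium triflates; the cationic product is too deactivated to lose the second silyl group.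

Step 3
Reactants: 3 N-(but-3-yn-1-yl)-4-methylbenzenesulfonamide; 7 phenyl[(trimethylsilyl)ethynyl]iodonium trifluoromethanesulfonate
Product: 9 N-(but-3-yn-1-yl)-4-methyl-N-[(trimethylsilyl)ethynyl]benzenesulfonamide, via potassium sulfonamidate 8 (not isolated)
Conditions: KHMDS (1.05 equiv), toluene, 0 °C; then 7 (1.2 equiv), 0 °C → rt
Reagents that add atoms: none
Why: N-alkynylation of a sulfonamide anion with an alkynyliodonium salt proceeds by conjugate addition at the silyl-bearing carbon, loss of iodobenzene to an alkylidene carbene and 1,2-shift to the ynamide, and one equivalent of base removes only the far more acidic N–H, not the terminal C–H.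

Step 4
Reactants: 9 N-(but-3-yn-1-yl)-4-methyl-N-[(trimethylsilyl)ethynyl]benzenesulfonamide
Product: 10 N-(but-3-yn-1-yl)-N-ethynyl-4-methylbenzenesulfonamide
Conditions: TBAF (1.1 equiv), wet THF, 0 °C, short reaction time
Reagents that add atoms: none
Why: Fluoride-induced protodesilylation of an alkynylsilane is fast at 0 °C, and the sulfonyl-stabilised ynamide should survive the brief exposure to give the terminal diyne.

Step 5
Reactants: 10 N-(but-3-yn-1-yl)-N-ethynyl-4-methylbenzenesulfonamide; 4 bis(trimethylsilyl)acetylene
Product: 11 1-tosyl-5,6-bis(trimethylsilyl)indoline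
Conditions: CpCo(CO)2 (10 mol %), 4 as solvent (large excess, recovered by distillation), hν (visible lamp), reflux, syringe-pump addition of 10 over ca. 12 h, Ar
Reagents that add atoms: none
Why: Light and heat strip CO from CpCo(CO)2, the CpCo fragment binds both tethered alkynes of 10 and couples them oxidatively to a bicyclic cobaltacyclopentadiene, which forges C3a–C7a; the disilylalkyne then coordinates and inserts, and reductive elimination forges C4–C5 and C6–C7 and releases the catalyst. The closest known reactions are the CpCo(CO)2-catalysed cocyclisation of hepta-1,6-diynes with bis(trimethylsilyl)acetylene to 5,6-disilylindanes and the metal-catalysed cyclotrimerisation of N-sulfonyl ynamide diynes to indolines. The five-membered ring (N1, C2, C3, C3a, C7a) closes by intramolecular oxidative cyclisation of the 1,6-diyne, enforced by the three-atom CH2–CH2–N tether, and the benzene ring closes by intermolecular alkyne insertion and reductive elimination, a formal [2+2+2] cycloaddition. No stereocentre is created. The step needs chemoselectivity for cross-cyclisation over oligomerisation of the diyne, which is secured because the bulky disilylalkyne does not trimerise with itself and can serve as solvent while 10 is kept dilute by slow addition; regiochemistry is not in question because the tether fixes C3a and C7a and the alkyne partner is symmetrical. The sulfonyl group lowers the donor strength of nitrogen, so the N-alkyne should behave toward cobalt like an ordinary terminal alkyne.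

Step 6
Reactants: 11 1-tosyl-5,6-bis(trimethylsilyl)indoline
Product: 13 5,6-dibromo-1-tosylindoline, via 5-bromo-6-silyl indoline 12 (not isolated)
Conditions: Br2 (2.2 equiv), pyridine (cat.), CH2Cl2, 0 °C → rt, dark
Reagents that add atoms: bromine, BrBr
Why: Electrophilic ipso substitution (bromodesilylation) is favoured at each silyl-bearing carbon by β-silicon stabilisation of the arenium ion and by relief of strain between the ortho silyl groups, first at C5 para to nitrogen and then at C6, and the saturated five-membered ring offers no competing enamine-type carbon.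

Step 7
Reactants: 13 5,6-dibromo-1-tosylindoline
Product: 14 5,6-dibromo-1-tosyl-1H-indole
Conditions: DDQ (2.5 equiv), chlorobenzene, reflux
Reagents that add atoms: none
Why: Quinone dehydrogenation (hydride abstraction from the C2/C3 ethylene bridge, then proton loss) is driven by aromatisation to the indole, and aryl bromides and the sulfonamide are inert to DDQ.

Step 8
Reactants: 14 5,6-dibromo-1-tosyl-1H-indole
Product: 16 2,5,6-tribromo-1-tosyl-1H-indole, via 2-lithioindole 15 (not isolated)
Conditions: LDA (1.1 equiv), THF, −78 °C, 45 min; then BrCCl2CCl2Br (1.2 equiv), −78 °C → rt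
Reagents that add atoms: 1,2-dibromo-1,1,2,2-tetrachloroethane, BrC(Cl)(Cl)C(Cl)(Cl)Br
Why: Sulfonyl-directed deprotonation of an N-sulfonylindole occurs at C2, its most acidic C–H, a lithium amide (not an alkyllithium) avoids bromine–lithium exchange at C5 and C6, and the aryllithium is brominated by the electrophilic bromine donor.

Step 9
Reactants: 16 2,5,6-tribromo-1-tosyl-1H-indole
Product: 18 2,5,6-tribromo-1-methyl-1H-indole, via potassium indolide 17 (not isolated)
Conditions: KOH (powdered, 5 equiv), DMSO, rt; then MeI (3 equiv), 0 °C → rt
Reagents that add atoms: iodomethane, CI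
Why: Hydroxide attacks the sulfonyl sulfur and releases the bromine-stabilised indolide (nucleophilic N–S cleavage of an N-sulfonylindole), which is N-methylated by SN2 reaction in the same dipolar aprotic medium.

Step 10
Reactants: 18 2,5,6-tribromo-1-methyl-1H-indole
Product: 19 2,5,6-tribromo-1-methylgramine [1-(2,5,6-tribromo-1-methyl-1H-indol-3-yl)-N,N-dimethylmethanamine]
Conditions: N,N-dimethylmethyleneiminium iodide (1.5 equiv), MeCN, 60 °C; aq. NaOH work-up
Reagents that add atoms: N,N-dimethylmethyleneiminium iodide, C=[N+](C)C.[I-]
Why: Mannich aminomethylation with a preformed iminium salt should take place at C3, the only free and the most nucleophilic position of the N-methylindole, and avoids the acidic aqueous conditions that a 2-bromoindole tolerates poorly.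

**Compound list**

1 | but-3-yn-1-amine | C#CCCN | starting material
2 | 4-toluenesulfonyl chloride | Cc1ccc(cc1)S(=O)(=O)Cl | starting material
3 | N-(but-3-yn-1-yl)-4-methylbenzenesulfonamide | C#CCCNS(=O)(=O)c1ccc(C)cc1 | intermediate
4 | bis(trimethylsilyl)acetylene | C[Si](C)(C)C#C[Si](C)(C)C | starting material
5 | (diacetoxyiodo)benzene | CC(=O)OI(OC(C)=O)c1ccccc1 | starting material
6 | [acetoxy(phenyl)-λ3-iodanyl] trifluoromethanesulfonate | CC(=O)OI(OS(=O)(=O)C(F)(F)F)c1ccccc1 | intermediate
7 | phenyl[(trimethylsilyl)ethynyl]iodonium trifluoromethanesulfonate | C[Si](C)(C)C#C[I+]c1ccccc1.[O-]S(=O)(=O)C(F)(F)F | intermediate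
8 | potassium (but-3-yn-1-yl)(4-methylbenzenesulfonyl)azanide | C#CCC[N-]S(=O)(=O)c1ccc(C)cc1.[K+] | intermediate
9 | N-(but-3-yn-1-yl)-4-methyl-N-[(trimethylsilyl)ethynyl]benzenesulfonamide | C#CCCN(C#C[Si](C)(C)C)S(=O)(=O)c1ccc(C)cc1 | intermediate
10 | N-(but-3-yn-1-yl)-N-ethynyl-4-methylbenzenesulfonamide | C#CCCN(C#C)S(=O)(=O)c1ccc(C)cc1 | intermediate
11 | 1-tosyl-5,6-bis(trimethylsilyl)indoline | Cc1ccc(cc1)S(=O)(=O)N1CCc2cc([Si](C)(C)C)c([Si](C)(C)C)cc21 | intermediate
12 | 5-bromo-1-tosyl-6-(trimethylsilyl)indoline | Cc1ccc(cc1)S(=O)(=O)N1CCc2cc(Br)c([Si](C)(C)C)cc21 | intermediate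
13 | 5,6-dibromo-1-tosylindoline | Cc1ccc(cc1)S(=O)(=O)N1CCc2cc(Br)c(Br)cc21 | intermediate
14 | 5,6-dibromo-1-tosyl-1H-indole | Cc1ccc(cc1)S(=O)(=O)n1ccc2cc(Br)c(Br)cc21 | intermediate
15 | 5,6-dibromo-2-lithio-1-tosyl-1H-indole | [Li]c1cc2cc(Br)c(Br)cc2n1S(=O)(=O)c1ccc(C)cc1 | intermediate
16 | 2,5,6-tribromo-1-tosyl-1H-indole | Cc1ccc(cc1)S(=O)(=O)n1c(Br)cc2cc(Br)c(Br)cc21 | intermediate
17 | potassium 2,5,6-tribromoindol-1-ide | Brc1cc2cc(Br)c(Br)cc2[n-]1.[K+] | intermediate
18 | 2,5,6-tribromo-1-methyl-1H-indole | Cn1c(Br)cc2cc(Br)c(Br)cc21 | intermediate
19 | 2,5,6-tribromo-1-methylgramine | CN(C)Cc1c(Br)n(C)c2cc(Br)c(Br)cc12 | target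

**Step count**

Total: 10 steps. Longest linear sequence: 9 steps (steps 1 and 3–10 from but-3-yn-1-amine; the branch through step 2 is equally long).

**Steps most likely to fail**

Step 5. The diyne may oligomerise or cyclise with itself faster than it captures the hindered alkyne, the terminal ynamide may decompose at reflux temperature, or cobalt may be tied up in inert cyclobutadiene complexes. The fallback gives up the benzannulation and brominates a preformed indole. It sets out from 2 together with commercial methyl 1H-indole-3-carboxylate (COC(=O)c1c[nH]c2ccccc12). Bromine in acetic acid should brominate C5 and C6 selectively, because the C3 ester shuts down the pyrrole ring, giving methyl 5,6-dibromo-1H-indole-3-carboxylate F1. Saponification (aq. NaOH, MeOH, reflux) should give 5,6-dibromo-1H-indole-3-carboxylic acid F2, which should lose carbon dioxide on heating to give 5,6-dibromo-1H-indole F3. N-Sulfonylation with 2 (NaH, DMF, 0 °C) comes back to the route at 14.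

Step 7. Hydride abstraction may be too slow, since the nitrogen lone pair is engaged by the sulfonyl group and the arene is electron-poor, so that long heating brings incomplete conversion or degradation. The fallback removes the sulfonyl group before the oxidation. It sets out from 13: concentrated H2SO4 at rt should cleave the N-aryl sulfonamide to 5,6-dibromoindoline F4. Activated MnO2 in CH2Cl2 should dehydrogenate the free indoline readily to 5,6-dibromo-1H-indole F3, the same compound as in the first fallback. Renewed sulfonylation with 2 (NaH, DMF, 0 °C) comes back to the route at 14.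

Step 8. Competing deprotonation at C7 or C4 next to a ring bromine, followed by bromine migration or aryne formation, or deprotonation of the tolyl methyl group, would erode the selectivity for C2. The fallback uses no carbanion and derives the C2 bromine from an oxindole carbonyl. It sets out from 14: KOH in DMSO followed by MeI, as in step 9, should give 5,6-dibromo-1-methyl-1H-indole F5. Pyridinium tribromide in aqueous tert-butanol should convert it into 3,3,5,6-tetrabromo-1-methylindolin-2-one F6. Zinc in acetic acid at rt should remove only the two aliphatic bromines and give 5,6-dibromo-1-methylindolin-2-one F7. Phosphorus oxybromide (1,2-dichloroethane, reflux) should turn the lactam into the 2-bromoindole, which comes back to the route at 18.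

**Further compounds**

F1 | step 5 | methyl 5,6-dibromo-1H-indole-3-carboxylate | COC(=O)c1c[nH]c2cc(Br)c(Br)cc12
F2 | step 5 | 5,6-dibromo-1H-indole-3-carboxylic acid | OC(=O)c1c[nH]c2cc(Br)c(Br)cc12
F3 | step 5 | 5,6-dibromo-1H-indole | Brc1cc2cc[nH]c2cc1Br
F4 | step 7 | 5,6-dibromoindoline | Brc1cc2CCNc2cc1Br
F5 | step 8 | 5,6-dibromo-1-methyl-1H-indole | Cn1ccc2cc(Br)c(Br)cc21
F6 | step 8 | 3,3,5,6-tetrabromo-1-methylindolin-2-one | CN1C(=O)C(Br)(Br)c2cc(Br)c(Br)cc21
F7 | step 8 | 5,6-dibromo-1-methylindolin-2-one | CN1C(=O)Cc2cc(Br)c(Br)cc21
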